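The route rests on reading the dihydrofuran ring of the target (O1, C2 with its guaiacyl ring, C3, C3a) as the pyranone ring of a flavanone minus one carbon: the CH2OH carbon on C3 is the former C4 carbonyl carbon. A trivalent-iodine oxidation shifts the benzo ring carbon C4a from C4 to C3, which contracts the six-membered ring to the five-membered one, expels C4 as a methyl ester and fixes the 2,3-trans relationship in one operation. Its precursor is an (R)-flavanone carrying 8-OMe, a 6-(3-chloropropyl) chain and a pivaloyl-masked guaiacyl group, made by catalytic asymmetric arylation of a chromone; hydride reduction and ferulate O-alkylation of the chloride complete the synthesis.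

Key step: step 6

Assumption: the antipode of the chiral diene that delivers the aryl group to the Si face of chromone C2 (giving 2R) is chosen from the ligand's stereochemical model and confirmed on the first run.

Step 1
Reactants: 1 dihydroconiferyl alcohol [4-(3-hydroxypropyl)-2-methoxyphenol]
Product: 2 4-(3-chloropropyl)-2-methoxyphenol
Conditions: PPh3 (1.3 equiv), NCS (1.3 equiv), THF, 0 °C (premixed), then 1, rt
Reagents that add atoms: N-chlorosuccinimide, O=C1CCC(=O)N1Cl
Why: Appel-type deoxychlorination, in which the preformed chlorophosphonium salt turns the primary alcohol into an alkoxyphosphonium ion that chloride displaces by SN2, while the phenol can only form a reversible aryloxyphosphonium species and is returned unchanged on work-up.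

Step 2
Reactants: 2 4-(3-chloropropyl)-2-methoxyphenol
Product: 4 1-[5-(3-chloropropyl)-2-hydroxy-3-methoxyphenyl]ethanone, via aryl acetate 3 (not isolated)
Conditions: AcOH, BF3·OEt2 (3 equiv), 90 °C; aq. NaOAc work-up
Reagents that add atoms: acetic acid, CC(=O)O
Why: Boron trifluoride-mediated C-acylation of a phenol through its acetate (Fries rearrangement), where the para position is blocked by the side chain, so the acyl group should settle at C6, the only free position ortho to the phenol oxygen and the one that gives the chelated ortho-hydroxy ketone, and BF3 is mild enough to spare the methyl ether and the primary chloride.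

Step 3
Reactants: 4 1-[5-(3-chloropropyl)-2-hydroxy-3-methoxyphenyl]ethanone
Product: 6 6-(3-chloropropyl)-8-methoxy-4H-chromen-4-one, via enaminone 5 (not isolated)
Conditions: Me2NCH(OMe)2 (2 equiv), toluene, 100 °C; concentrate; conc. HCl, CH2Cl2, 40 °C
Reagents that add atoms: N,N-dimethylformamide dimethyl acetal, COC(OC)N(C)C
Why: Enaminone annulation to a chromone, in which the methyl ketone condenses with the amide acetal to the vinylogous amide and, under acid, the ortho phenol adds to its β-carbon (6-endo oxa-Michael addition) and dimethylamine is expelled as its hydrochloride to leave the pyranone ring.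

Step 4
Reactants: 7 4-hydroxy-3-methoxyphenylboronic acid pinacol ester
Product: 8 2-methoxy-4-(4,4,5,5-tetramethyl-1,3,2-dioxaborolan-2-yl)phenyl pivalate
Conditions: t-BuCOCl (1.2 equiv), Et3N, DMAP (cat.), CH2Cl2, 0 °C to rt
Reagents that add atoms: pivaloyl chloride, CC(C)(C)C(=O)Cl
Why: Ordinary DMAP-catalysed O-acylation of a phenol that leaves the pinacol boronate untouched and installs a hindered ester that lowers the electron density of the ring and shields the phenol from the oxidant of step 6.

Step 5
Reactants: 6 6-(3-chloropropyl)-8-methoxy-4H-chromen-4-one; 8 2-methoxy-4-(4,4,5,5-tetramethyl-1,3,2-dioxaborolan-2-yl)phenyl pivalate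
Product: 9 (2R)-6-(3-chloropropyl)-8-methoxy-2-[3-methoxy-4-(pivaloyloxy)phenyl]chroman-4-one
Conditions: [RhCl(C2H4)2]2 (2.5 mol%), chiral diene Ph-bod* (2,5-diphenylbicyclo[2.2.2]octa-2,5-diene, 5.5 mol%, antipode giving 2R), K3PO4 (0.5 equiv, aq.), 1,4-dioxane/H2O 10:1, 40 °C; 8 (2.5 equiv)
Reagents that add atoms: none
Why: Hayashi–Miyaura asymmetric 1,4-addition with a monovalent rhodium diene catalyst, in which the boronate transmetalates to an oxygen-bound rhodium species, the aryl-rhodium inserts the chromone C2=C3 bond on the C2 Si face left open by the chiral diene, and protonation of the rhodium enolate releases the flavanone, so the catalyst alone should set the new C2 stereocentre as R while the mild substoichiometric base limits ring opening of the product.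

Step 6
Reactants: 9 (2R)-6-(3-chloropropyl)-8-methoxy-2-[3-methoxy-4-(pivaloyloxy)phenyl]chroman-4-one
Product: 12 methyl (2R,3R)-5-(3-chloropropyl)-7-methoxy-2-[3-methoxy-4-(pivaloyloxy)phenyl]-2,3-dihydrobenzofuran-3-carboxylate, via enol ether 10 (not isolated), via C3-iodanyl dimethyl ketal 11 (not isolated)
Conditions: PhI(OAc)2 (1.2 equiv), HC(OMe)3 (solvent), conc. H2SO4 (0.3 equiv), rt
Reagents that add atoms: trimethyl orthoformate, COC(OC)OC
Why: Acid and trimethyl orthoformate convert the ketone into its methyl enol ether, which attacks the trivalent iodine reagent through C3 on the face anti to the C2 aryl group, and methanol then adds at C4 to give a ketal whose equatorial C3 iodanyl group is antiperiplanar to the C4–C4a bond. Loss of iodobenzene is assisted by the benzo ring: C4a shifts from C4 to C3 through a phenonium-like bridged transition state, forming the C3–C3a bond, breaking C4–C4a and leaving a dimethoxycarbenium ion at the extruded carbon, which gives up a methyl group to become the methyl ester. The closest known reaction type is the hypervalent iodine (or thallium trinitrate, Tl(NO3)3) oxidative ring contraction of flavanones to trans methyl 2-aryl-2,3-dihydrobenzofuran-3-carboxylates, a relative of the oxidative 1,2-aryl shift of aryl ketones to arylacetates. The dihydrofuran ring is not cyclised from an open chain but arises by contraction of the pyranone ring, the ipso carbon displacing iodine at C3 in a 3-exo-tet sense. C3 is the only new stereocentre: anti addition of iodine followed by migration with inversion should place the ester trans to the C2 aryl group (also the thermodynamic arrangement), so the existing C2 centre controls it, and C2 itself is never ionised and should keep its configuration. The step must favour ring contraction over 2-aryl migration (isoflavone) and dehydrogenation (flavone); the ring oxygen ortho to the migrating carbon raises its migratory aptitude, the trans-diequatorial iodanyl ketal has the required alignment, and the pivaloyloxy group makes the C2 aryl ring a poorer migrating group and protects it from oxidation.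

Step 7
Reactants: 12 methyl (2R,3R)-5-(3-chloropropyl)-7-methoxy-2-[3-methoxy-4-(pivaloyloxy)phenyl]-2,3-dihydrobenzofuran-3-carboxylate
Product: 13 4-[(2R,3S)-5-(3-chloropropyl)-3-(hydroxymethyl)-7-methoxy-2,3-dihydrobenzofuran-2-yl]-2-methoxyphenol
Conditions: i-Bu2AlH (6 equiv), CH2Cl2, −78 to 0 °C; aq. KNaC4H4O6 (potassium sodium tartrate) work-up
Reagents that add atoms: none
Why: Aluminium hydride reduction in which i-Bu2AlH takes the methyl ester through the aldehyde to the primary alcohol and cleaves the aryl pivalate reductively in the same pot, under non-basic conditions that should neither epimerise C3 nor open the ring nor touch the primary chloride, so both stereocentres are carried over (C3 is named S only because the substituent priorities change).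

Step 8
Reactants: 13 4-[(2R,3S)-5-(3-chloropropyl)-3-(hydroxymethyl)-7-methoxy-2,3-dihydrobenzofuran-2-yl]-2-methoxyphenol; 14 trans-ferulic acid
Product: 16 3-[(2R,3S)-2-(4-hydroxy-3-methoxyphenyl)-3-(hydroxymethyl)-7-methoxy-2,3-dihydrobenzofuran-5-yl]propyl (E)-3-(4-hydroxy-3-methoxyphenyl)prop-2-enoate (target CNP0149450.1), via primary iodide 15 (not isolated)
Conditions: KHCO3 (1.5 equiv), KI (0.2 equiv), DMF, 65 °C; 14 (1.5 equiv)
Reagents that add atoms: none
Why: Chemoselective carboxylate O-alkylation (SN2 with in situ Finkelstein activation), in which bicarbonate deprotonates only the carboxylic acid, so the ferulate anion rather than the phenols or the primary alcohol should displace the transient primary iodide, and the E alkene of ferulic acid and both ring stereocentres are not involved.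

Compound list
1 | dihydroconiferyl alcohol, 4-(3-hydroxypropyl)-2-methoxyphenol | COc1cc(CCCO)ccc1O | starting material
2 | 4-(3-chloropropyl)-2-methoxyphenol | COc1cc(CCCCl)ccc1O | intermediate
3 | 4-(3-chloropropyl)-2-methoxyphenyl acetate | COc1cc(CCCCl)ccc1OC(C)=O | intermediate (not isolated)
4 | 1-[5-(3-chloropropyl)-2-hydroxy-3-methoxyphenyl]ethanone | CC(=O)c1cc(CCCCl)cc(OC)c1O | intermediate
5 | (E)-1-[5-(3-chloropropyl)-2-hydroxy-3-methoxyphenyl]-3-(dimethylamino)prop-2-en-1-one | CN(C)/C=C/C(=O)c1cc(CCCCl)cc(OC)c1O | intermediate (not isolated)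
6 | 6-(3-chloropropyl)-8-methoxy-4H-chromen-4-one | O=c1ccoc2c(OC)cc(CCCCl)cc12 | intermediate
7 | 4-hydroxy-3-methoxyphenylboronic acid pinacol ester | COc1cc(B2OC(C)(C)C(C)(C)O2)ccc1O | starting material
8 | 2-methoxy-4-(4,4,5,5-tetramethyl-1,3,2-dioxaborolan-2-yl)phenyl pivalate | COc1cc(B2OC(C)(C)C(C)(C)O2)ccc1OC(=O)C(C)(C)C | intermediate
9 | (2R)-6-(3-chloropropyl)-8-methoxy-2-[3-methoxy-4-(pivaloyloxy)phenyl]chroman-4-one | O=C1C[C@H](c2ccc(OC(=O)C(C)(C)C)c(OC)c2)Oc2c(OC)cc(CCCCl)cc12 | intermediate
10 | (2R)-6-(3-chloropropyl)-4,8-dimethoxy-2-[3-methoxy-4-(pivaloyloxy)phenyl]-2H-chromene | COC1=C[C@H](c2ccc(OC(=O)C(C)(C)C)c(OC)c2)Oc2c(OC)cc(CCCCl)cc12 | intermediate (not isolated)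
11 | 2,3-trans-3-[acetoxy(phenyl)-λ3-iodanyl]-6-(3-chloropropyl)-4,4,8-trimethoxy-2-[3-methoxy-4-(pivaloyloxy)phenyl]chromane (formally 2S,3S because iodine raises the priority of C3; C2 unchanged in space) | COC1(OC)[C@@H](I(OC(C)=O)c2ccccc2)[C@H](c2ccc(OC(=O)C(C)(C)C)c(OC)c2)Oc2c(OC)cc(CCCCl)cc12 | intermediate (not isolated)
12 | methyl (2R,3R)-5-(3-chloropropyl)-7-methoxy-2-[3-methoxy-4-(pivaloyloxy)phenyl]-2,3-dihydrobenzofuran-3-carboxylate (2,3-trans) | ClCCCc1cc(OC)c2c(c1)[C@@H](C(=O)OC)[C@H](c1ccc(OC(=O)C(C)(C)C)c(OC)c1)O2 | intermediate
13 | 4-[(2R,3S)-5-(3-chloropropyl)-3-(hydroxymethyl)-7-methoxy-2,3-dihydrobenzofuran-2-yl]-2-methoxyphenol | ClCCCc1cc(OC)c2c(c1)[C@@H](CO)[C@H](c1ccc(O)c(OC)c1)O2 | intermediate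
14 | trans-ferulic acid | COc1cc(/C=C/C(=O)O)ccc1O | starting material
15 | 4-[(2R,3S)-3-(hydroxymethyl)-5-(3-iodopropyl)-7-methoxy-2,3-dihydrobenzofuran-2-yl]-2-methoxyphenol | ICCCc1cc(OC)c2c(c1)[C@@H](CO)[C@H](c1ccc(O)c(OC)c1)O2 | intermediate (not isolated)
16 | 3-[(2R,3S)-2-(4-hydroxy-3-methoxyphenyl)-3-(hydroxymethyl)-7-methoxy-2,3-dihydrobenzofuran-5-yl]propyl (E)-ferulate, CNP0149450.1 | COc1cc(/C=C/C(=O)OCCCc2cc(OC)c3c(c2)[C@@H](CO)[C@H](c2ccc(O)c(OC)c2)O3)ccc1O | target

Total step count: 8 steps.
Longest linear sequence: 7 steps (steps 1, 2, 3, 5, 6, 7 and 8 from dihydroconiferyl alcohol); step 4 is a one-step side branch.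

Steps most likely to fail

Step 5. Transmetalation of the pinacol boronate to rhodium and insertion of the weakly electrophilic chromone may be slow, so that protodeboronation outruns addition. Base-induced ring opening and reclosure of the flavanone may also erode the enantiomeric purity. The fallback changes the boron partner and the catalytic manifold to a base-free cationic divalent palladium system. Setting out from 8, the pinacol ester is cleaved (NaIO4, NH4OAc, acetone/H2O, rt) to [3-methoxy-4-(pivaloyloxy)phenyl]boronic acid F1. F1 is then added to chromone 6 with Pd(OCOCF3)2 (5 mol%), the appropriate antipode of the tert-butyl pyridine-oxazoline t-BuPyOx (6 mol%), NH4PF6 and water in 1,2-dichloroethane at 60 °C, coming back to the route at flavanone 9.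

Step 6. The iodanyl ketal may partition toward migration of the C2 aryl group or toward elimination instead of benzo-ring migration, and the oxidant may attack the electron-rich benzo ring. The fallback is a carbene-based ring contraction (Wolff rearrangement) that makes the same C3–C3a bond. Setting out from 9, LiN(SiMe3)2 and CF3CO2CH2CF3 (THF, −78 °C) give the crude 3-(trifluoroacetyl)flavanone F2. Detrifluoroacetylative diazo transfer (MsN3, Et3N, H2O, MeCN, rt) gives the 3-diazoflavanone F3. Irradiation in methanol contracts the ring and should give the ester as a mixture of 12 and its cis epimer F4. DBU in toluene then equilibrates F4 to the trans ester, coming back to the route at 12.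

Step 2. Acyl transfer may go to the position para to the methoxy group instead of ortho to the phenol oxygen, or the Lewis acid may attack the methyl ether at the temperature needed. The fallback fixes the regiochemistry by chelation-controlled formylation. Setting out from 2, magnesium-mediated ortho-formylation (MgCl2, Et3N, paraformaldehyde, THF, reflux; Casnati–Skattebøl conditions) gives 5-(3-chloropropyl)-2-hydroxy-3-methoxybenzaldehyde F5. MeMgBr (2.2 equiv, THF, 0 °C) gives the carbinol 4-(3-chloropropyl)-2-(1-hydroxyethyl)-6-methoxyphenol F6. MnO2 (CH2Cl2, rt) oxidises the benzylic alcohol, coming back to the route at acetophenone 4.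

Further compounds
F1 | step 5 | [3-methoxy-4-(pivaloyloxy)phenyl]boronic acid | COc1cc(B(O)O)ccc1OC(=O)C(C)(C)C
F2 | step 6 | (2R)-6-(3-chloropropyl)-8-methoxy-2-[3-methoxy-4-(pivaloyloxy)phenyl]-3-(trifluoroacetyl)chroman-4-one (crude, C3 not defined) | O=C1C(C(=O)C(F)(F)F)[C@H](c2ccc(OC(=O)C(C)(C)C)c(OC)c2)Oc2c(OC)cc(CCCCl)cc12
F3 | step 6 | 6-(3-chloropropyl)-3-diazo-8-methoxy-2-[3-methoxy-4-(pivaloyloxy)phenyl]chroman-4-one (C2 unchanged in space, formally 2S) | O=C1C(=[N+]=[N-])[C@H](c2ccc(OC(=O)C(C)(C)C)c(OC)c2)Oc2c(OC)cc(CCCCl)cc12
F4 | step 6 | methyl (2R,3S)-5-(3-chloropropyl)-7-methoxy-2-[3-methoxy-4-(pivaloyloxy)phenyl]-2,3-dihydrobenzofuran-3-carboxylate (2,3-cis epimer) | ClCCCc1cc(OC)c2c(c1)[C@H](C(=O)OC)[C@H](c1ccc(OC(=O)C(C)(C)C)c(OC)c1)O2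
F5 | step 2 | 5-(3-chloropropyl)-2-hydroxy-3-methoxybenzaldehyde | O=Cc1cc(CCCCl)cc(OC)c1O
F6 | step 2 | 4-(3-chloropropyl)-2-(1-hydroxyethyl)-6-methoxyphenol (racemic carbinol) | CC(O)c1cc(CCCCl)cc(OC)c1O
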